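The furan is cut at its O1–C2 bond and at both bonds of the ester carbonyl (CH2–C(=O) and C(=O)–OMe). One PdI2/KI-catalysed oxidative carbonylation with CO, methanol and air closes the furan ring and builds the ester in a single operation. The feature exploited is the furan ring whose C2, flanked by O1, bears a one-carbon spacer to the ester: O1–C2 arises from hydroxyl attack on an alkyne, and the spacer carbon is the former alkyne terminus. The precursor is racemic (Z)-henicos-3-en-1-yn-5-ol: its carbinol carbon carries the hexadecyl chain (future C5), its Z alkene becomes C3–C4, and its ethynyl group supplies C2 and the CH2.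

Key step: step 5

Remark: the target is achiral and the carbinol centre of the enynol is erased on aromatisation, so all carbinols are carried as racemates. Compound 2 is also assumed to be purchasable, which would shorten the route by one step.

Step 1
Reactants: 1 ethyl propiolate (ethyl prop-2-ynoate)
Product: 2 ethyl (Z)-3-iodoprop-2-enoate
Conditions: NaI, AcOH, 70 °C
Reagents that add atoms: sodium iodide, [Na+].[I-]
Why: Conjugate hydroiodination of the ynoate, in which iodide adds to the β-carbon and the resulting allenolate is protonated by acetic acid anti to iodine, should give the Z β-iodoacrylate under kinetic control.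

Step 2
Reactants: 2 ethyl (Z)-3-iodoprop-2-enoate; 3 1-bromohexadecane
Product: 6 (Z)-1-iodononadec-1-en-3-ol (racemic), via hexadecylmagnesium bromide 4 (not isolated), via (Z)-3-iodoprop-2-enal 5 (not isolated)
Conditions: (a) 3, Mg, THF, reflux (separate flask); (b) 2, i-Bu2AlH (1.05 equiv), CH2Cl2, −78 °C; (c) solution of 4 (1.5 equiv), −78 to 0 °C; aq. potassium sodium tartrate
Reagents that add atoms: none
Why: Partial ester reduction with i-Bu2AlH at −78 °C stops at the aldehyde oxidation level, and the Z β-iodoenal 5 is captured in the same flask by Grignard 1,2-addition of 4 before it can isomerise to the E form; the new carbinol centre forms as a racemate, which is acceptable because it is lost in step 5.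

Step 3
Reactants: 6 (Z)-1-iodononadec-1-en-3-ol; 7 ethynyltrimethylsilane
Product: 8 (Z)-1-(trimethylsilyl)henicos-3-en-1-yn-5-ol (racemic)
Conditions: Pd(PPh3)2Cl2 (2 mol %), CuI (4 mol %), Et3N, THF, rt, degassed
Reagents that add atoms: none
Why: In this Sonogashira coupling, oxidative addition of zerovalent palladium into the alkenyl C–I bond, transmetalation from the copper acetylide and reductive elimination all proceed with retention at the alkene, so the Z geometry should be carried over, and the free secondary hydroxyl is tolerated.

Step 4
Reactants: 8 (Z)-1-(trimethylsilyl)henicos-3-en-1-yn-5-ol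
Product: 9 (Z)-henicos-3-en-1-yn-5-ol (racemic)
Conditions: K2CO3 (0.2 equiv), MeOH, 0 °C to rt
Reagents that add atoms: none
Why: Base-catalysed protodesilylation, in which methoxide attacks silicon and methanol protonates the alkynyl anion, is mild enough to leave the Z alkene and the carbinol untouched if the mixture is kept cold and worked up promptly.

Step 5
Reactants: 9 (Z)-henicos-3-en-1-yn-5-ol
Product: 11 methyl 2-(5-hexadecylfuran-2-yl)acetate, via furan-2(5H)-ylidene ester 10 (not isolated)
Conditions: PdI2 (1 mol %), KI (10 mol %), CO/air 9:1 (ca. 100 atm, autoclave), MeOH, 70 °C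
Reagents that add atoms: carbon monoxide, [C-]#[O+]; methanol, CO
Why: Divalent palladium (the tetraiodopalladate formed from PdI2 and KI) binds the terminal alkyne, and the C5 hydroxyl attacks the internal alkyne carbon anti to the metal, closing the five-membered ring through the O1–C2 bond in a 5-exo-dig mode to give an (E)-alkenylpalladium iodide. Migratory insertion of CO and methanolysis of the acylpalladium species then form the CH2–C(=O) and C(=O)–OMe bonds and release the ylidene ester 10, HI and zerovalent palladium, which oxygen and iodide return to PdI2. Ester 10 should tautomerise under the reaction conditions, its ring C5 hydrogen moving to the exocyclic carbon, to give the aromatic furan 11; the carbinol stereocentre disappears and no new one is created. The closest known reaction type is the PdI2/KI-catalysed oxidative cyclisation–alkoxycarbonylation of (Z)-2-en-4-yn-1-ols to furan-2-ylacetic esters. The step needs ring closure to precede carbonylation and CO insertion to outrun protonolysis of the alkenylpalladium species. The Z alkene holds the hydroxyl within reach of the bound alkyne, the terminal alkyne leaves the exocyclic carbon as the only carbonylation site, and the high CO pressure favours insertion.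

Compound list
1 | ethyl propiolate (ethyl prop-2-ynoate) | C#CC(=O)OCC | starting material
2 | ethyl (Z)-3-iodoprop-2-enoate | CCOC(=O)/C=C\I | intermediate
3 | 1-bromohexadecane | CCCCCCCCCCCCCCCCBr | starting material
4 | hexadecylmagnesium bromide | CCCCCCCCCCCCCCCC[Mg]Br | intermediate
5 | (Z)-3-iodoprop-2-enal | O=C/C=C\I | intermediate
6 | (Z)-1-iodononadec-1-en-3-ol (racemic) | CCCCCCCCCCCCCCCCC(O)/C=C\I | intermediate
7 | ethynyltrimethylsilane | C#C[Si](C)(C)C | starting material
8 | (Z)-1-(trimethylsilyl)henicos-3-en-1-yn-5-ol (racemic) | CCCCCCCCCCCCCCCCC(O)/C=C\C#C[Si](C)(C)C | intermediate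
9 | (Z)-henicos-3-en-1-yn-5-ol (racemic) | CCCCCCCCCCCCCCCCC(O)/C=C\C#C | intermediate
10 | methyl (E)-2-(5-hexadecylfuran-2(5H)-ylidene)acetate (racemic) | COC(=O)/C=C1\C=CC(CCCCCCCCCCCCCCCC)O1 | intermediate
11 | methyl 2-(5-hexadecylfuran-2-yl)acetate | CCCCCCCCCCCCCCCCc1ccc(CC(=O)OC)o1 | target

Total step count: 5. Longest linear sequence: 5 steps (1 → 2 → 6 → 8 → 9 → 11); the Grignard reagent 4 is prepared from 3 within step 2.

Steps most likely to fail

Step 5. Protonolysis of the alkenylpalladium intermediate may outrun CO insertion, giving cycloisomerisation without the ester carbon, or double alkoxycarbonylation of the free alkyne may precede ring closure. Fallback: setting out from 6, a Sonogashira coupling with methyl propiolate (Pd(PPh3)2Cl2, CuI, K2CO3, THF, slow addition of the propiolate) would give methyl (Z)-6-hydroxydocos-4-en-2-ynoate F1, which already holds the ester carbon. Base (DBU or the K2CO3 present) should then drive a 5-exo-dig oxa-Michael addition of the hydroxyl to the ynoate β-carbon. This would give the ylidene ester as 10 and/or its geometric isomer methyl (Z)-2-(5-hexadecylfuran-2(5H)-ylidene)acetate F2, and both tautomerise to 11, where the route ends. No CO or oxidant is needed on this path.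

Step 2. Reduction may run past the aldehyde level, or the β-iodoenal may isomerise from Z to E before the Grignard reagent captures it, carrying an alkene geometry that cannot cyclise in step 5. Fallback: setting out from 4 (made from 3), addition to purchased 3-(trimethylsilyl)prop-2-ynal (THF, −78 °C) would give 1-(trimethylsilyl)nonadec-1-yn-3-ol F3. Iododesilylation (N-iodosuccinimide, AgNO3 cat., DMF) would give 1-iodononadec-1-yn-3-ol F4. A cis-selective diimide reduction (2-nitrobenzenesulfonyl hydrazide, Et3N, THF/i-PrOH) would then deliver 6, where the route is rejoined. The Z geometry is set by syn delivery of two hydrogens, and no isomerisable enal is involved.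

Step 4. The liberated enynol may undergo base-induced cycloisomerisation to a furan lacking the ester carbon, or the sensitive terminal enyne may degrade on concentration. Fallback: setting out from 6, a Stille coupling with tributyl(ethynyl)stannane (Pd(PPh3)4, THF, rt to 50 °C) would install the free ethynyl group directly and return to the route at 9. This bypasses 8 and any basic deprotection and makes no new compound (F0).

Further compounds
F1 | step 5 | methyl (Z)-6-hydroxydocos-4-en-2-ynoate (racemic) | CCCCCCCCCCCCCCCCC(O)/C=C\C#CC(=O)OC
F2 | step 5 | methyl (Z)-2-(5-hexadecylfuran-2(5H)-ylidene)acetate (racemic) | COC(=O)/C=C1/C=CC(CCCCCCCCCCCCCCCC)O1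
F3 | step 2 | 1-(trimethylsilyl)nonadec-1-yn-3-ol (racemic) | CCCCCCCCCCCCCCCCC(O)C#C[Si](C)(C)C
F4 | step 2 | 1-iodononadec-1-yn-3-ol (racemic) | CCCCCCCCCCCCCCCCC(O)C#CI
F0 | step 4 | none | none
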